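Atom numbers C1–C20 are labdane numbers of the target: ring A = C1–C5 and C10, ring B = C5–C10, C17 is the methyl on C8, C20 the methyl on C10, and C11–C16 form the side chain.

## Analysis of the target

The target is a labdane-type lactone, (5S,6S,10S,13S)-6β,13-dihydroxy-7-oxolabd-8-en-15,16-olide. It has a trans-fused decalin with a gem-dimethyl group at C4 and an angular methyl at C10. Ring B holds a tetrasubstituted C8=C9 enone with the carbonyl at C7, a methyl on C8 and a secondary hydroxyl at C6. An ethylene tether (C11–C12) joins C9 to C13 of a 3-hydroxy-γ-butyrolactone (C13–C16–O–C15(=O)–C14). C5, C6 and C10 are contiguous: H5 is α, the C10 methyl is β, and the C6 hydroxyl is β, that is axial and syn to both the C10 methyl and the 4β-methyl. C13 is a tertiary carbinol separated from the ring stereocentres by two methylenes and the sp2 carbon C9, so it cannot be relayed from the ring and must be set on its own. The α-ketol (C6–OH next to C7=O) can epimerise to the equatorial 6α-alcohol or enolise under base, and the β-hydroxy lactone can lose water or open under base. The hard points are the enantioselective quaternary centre C10, the contra-thermodynamic axial oxygen at C6, and the hindered enone whose C9 is next to C10. The strategy rests on the position of C5 between the quaternary carbons C4 and C10. Ring A can therefore be a 2,2,6,6-tetrasubstituted cyclohexanone with C5 as its carbonyl carbon; it cannot enolise and can only accept. Ring B is built onto it by a C5=C6 aldol condensation of a side-chain ketone that already carries the C6 oxygen.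

## Retrosynthetic reasoning

**38 back to 33.** The last bonds made are the lactone C15–O bond and the O–H bonds at C6, C13 and C16. Target 38 is traced to acid 35, with O6 as a MOM ether and O13/O16 as an acetonide. One acidic step should remove both acetals and let the primary C16 hydroxyl close the five-membered lactone through 36 and 37. This keeps the base-labile α-ketol and β-hydroxy lactone out of every basic step. Acid 35 comes from alcohol 34 and silyl ether 33, so C15 is oxidised only after the carbanion chemistry is finished.

**33 back to 19 and 30.** The C9–C11 bond is cut next. C9 is sp2 in 38, so the bond can be formed without control at C9, and the cut separates the ring stereotriad from C13. Forward, Grignard reagent 31 from bromide 30 must add in conjugate fashion to enone 19 at the carbon next to C10. The enolate is trapped as silyl enol ether 32 so that the C8=C9 bond can be restored regiospecifically to give 33. A cut at C12–C13 was not taken because it would build the tertiary carbinol on the finished ring system with no source of stereocontrol.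

**30 back to 20 and 22.** Bromide 30 holds C11–C16 with C13 masked. Its C12–C13 bond is cut to allyl bromide 22 and dioxolanone 21 of (S)-malic acid 20. The four carbons of 20 become C16, C13, C14 and C15. Alkylation of enolate 23 on the face left by the hydrogen should give 24 with retention, which is the configuration needed at C13. Reduction (25), acetonide formation (26), silylation (27), ozonolytic shortening of the allyl group (28, 29) and bromination give 30. The two two-carbon arms stay distinct because one comes from the chain of 20 and the other from 22.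

**19 back to 14.** Enone 19 differs from ketone 14 by the C8–C17 bond and the C8=C9 unsaturation. Both come from C8 enolates (15, then 17): methylation to 16, silylation to 18 and dehydrosilylation. This is done before the side chain arrives so that the final enone is later made from a regiodefined enolate.

**14 back to 12.** The C5–H and C6–H bonds are cut to give enone 12. Two hydrogens added to the α face of C5=C6, away from the C10 methyl, create the trans fusion and push the C6 oxygen into the β position. Because the oxygen is already on C6, no reagent has to approach the hindered β face. The forward step is a dissolving-metal reduction through enolate 13 with kinetic protonation.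

**12 back to 10.** Ring B is opened at C5=C6, giving diketone 10. Forward, the C6 enolate of the side-chain ketone adds to the ring carbonyl C5 (aldol 11) and water is lost. The cut is made here because the acceptor carbonyl cannot enolise and only one enolate can reach it through a six-membered transition state, so one ring and one skeletal bond form without any selectivity problem.

**10 back to 5.** The C6–C7 bond of 10 is cut to aldehyde 8 and a one-carbon α-alkoxy carbanion; addition gives 9 and oxidation gives 10. Aldehyde 8 comes from the allyl group of 5 by anti-Markovnikov hydration (6, 7) and oxidation. The three allyl carbons become C9, C8 and C7.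

**5 back to 1 and 2.** The C9–C10 bond is cut by a decarboxylative asymmetric allylation of enol carbonate 4, made from ketone 1 through enolate 3 and chloroformate 2. Ketone 1 has one enolisable carbon, so regiochemistry is fixed. This is the only step that creates absolute configuration in the ring part.

## Alternatives that were turned down

**Alternative 1:** The disconnection cuts C4–C5, C9–C10 and C8–O, back to the acyclic trienone (5E,9E)-farnesylacetone A1. In the forward key step a chiral binaphthol monoether, activated by a tin Lewis acid, protonates the terminal alkene; the chain folds chair–chair and the ketone oxygen traps the C8 cation to give sclareol oxide A2.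
- For it: rings A and B, the trans fusion and C5, C9 and C10 arise in one step from a cheap achiral chain, and A2 already contains C11–C13, C16 and C17.
- Against it: A2 has no oxygen at C6 or C7. C6 is an unactivated methylene that could only be oxidised after C7, through the C6 enolate of a 7-ketone. An electrophilic oxygen would then enter from the open α face and give the 6α-alcohol, the wrong epimer.
- Against it: C13 in A2 is an enol-ether carbon. It would have to be rebuilt from a methyl ketone by oxidising C16 and adding C14–C15 to an acyclic carbonyl flanked by two similar CH2 groups, with no control from the ring.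
- Against it: proton-initiated polyene cyclisations usually need a full equivalent of the chiral acid and geometrically pure A1.
- Comparison: it is clearly stronger in ring-construction step economy (one step against seven to reach 12). The chosen route offers in its place the C6 oxygen installed before ring B closes and C13 from the chiral pool.

**Alternative 2:** The disconnection cuts C14–C15 and C15–O of the lactone, back to the oxetane A3, in which C13 bears a silyloxy group and two diastereotopic CH2–O arms. In the forward key step a chiral chromium–salen cation paired with a cobalt tetracarbonyl anion opens one C–O bond, a carbonyl is inserted, and the alkoxide closes on the acyl to give the bis(triethylsilyl) ether A4 of the target.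
- For it: the lactone and C13 appear in one catalytic step at the very end, and the side chain of A3 would be short to prepare. On side-chain step count it is stronger than the ten operations spent here on C11–C16.
- Against it: ring-expanding carbonylation of oxetanes is known, but discrimination between the C–O bonds of a 3,3-disubstituted oxetane by such an ion pair is not established.
- Against it: the nearest stereocentre is too remote to help, so poor selectivity would give C13 epimers of A4 that are hard to separate.
- Against it: the Lewis acid could also ionise the tertiary silyloxy oxetane or bind the enone.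
- Against it: it says nothing about the decalin. Ring B with its axial C6 oxygen would still have to be made, essentially as here.
- Comparison: the chosen route is longer in the side chain but gives a C13 configuration that follows from retention in a well-understood alkylation.

**Alternative 3:** The disconnection cuts C1–C10 and C4–C5, back to 2,6-dimethyl-1,4-benzoquinone A5 as ring B and 4-methylpenta-1,3-diene A6. In the forward key step a chiral oxazaborolidinium catalyst mediates the Diels–Alder reaction and gives the cis-fused adduct A7 (ring A 2-ene, ring B 7-ene-6,9-dione).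
- For it: ring A, the quaternary C10 and the C8 methyl come in one catalytic step, and every ring-B carbon is functionalised. In brevity of ring construction it is stronger than the chosen route.
- Against it: A6 carries a cis-methyl at its reacting terminus, which disfavours the s-cis conformer, and it must form a bond to C5 next to the new quaternary C4, so it is a reluctant diene.
- Against it: A7 is cis-fused and needs epimerisation at C5, and it has an extra C2=C3 alkene.
- Against it: the oxygens sit at C6 and C9, whereas the target needs them at C6 (as a β-alcohol) and C7. The side chain would have to add 1,2 to the C9 carbonyl, which is flanked by C10 and the C8 methyl, in the presence of the more accessible C6 carbonyl and the C7 acceptor position. An oxidative 1,3-transposition would then have to move the oxygen to C7.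
- Comparison: the chosen route takes seven steps to reach 12, but each oxygen is placed where it ends up and the side chain is attached by conjugate addition to the only enone present.

Key step: step 7

Remark on the chemistry: the sense of induction of the PHOX ligand in step 2 is taken to follow the 2-allyl-2-methylcyclohexanone series, where the (S)-ligand is associated with the (S)-ketone; the (R)-ligand is therefore specified, and the antipodal ligand would be used if the sense proved opposite. Ketone 1 is used as the racemate because its stereocentre is erased in step 1.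

## Route

**Step 1**
Reactants: 1 2,2,6-trimethylcyclohexan-1-one; 2 allyl chloroformate
Product: 4 allyl 2,6,6-trimethylcyclohex-1-en-1-yl carbonate, via lithium enolate 3 (not isolated)
Conditions: LiN(SiMe3)2, THF, 0 °C; then 2, −78 °C to rt
Reagents that add atoms: none
Why: Ketone 1 has one enolisable position, so a single tetrasubstituted enolate 3 forms; this hindered enolate is acylated on oxygen by the chloroformate (enol carbonate formation).

**Step 2**
Reactants: 4 allyl 2,6,6-trimethylcyclohex-1-en-1-yl carbonate
Product: 5 (2R)-2-allyl-2,6,6-trimethylcyclohexan-1-one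
Conditions: Pd2(dba)3 (2.5 mol %), (R)-t-Bu-PHOX [(R)-4-tert-butyl-2-(2-diphenylphosphinophenyl)-4,5-dihydrooxazole] (6 mol %), THF, 25 °C
Reagents that add atoms: none
Why: Decarboxylative asymmetric allylic alkylation (Tsuji–Trost type): zerovalent palladium ionises the allyl carbonate, CO2 is lost, and C–C bond formation within the chiral allylpalladium enolate sets the quaternary C10. Any minor enantiomer would become a separable diastereomer after step 19, because C13 comes from the chiral pool.

**Step 3**
Reactants: 5 (2R)-2-allyl-2,6,6-trimethylcyclohexan-1-one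
Product: 7 (2R)-2-(3-hydroxypropyl)-2,6,6-trimethylcyclohexan-1-one, via B-alkyl-9-BBN adduct 6 (not isolated)
Conditions: 9-BBN, THF, 0 °C to rt; then NaOH, H2O2, H2O, 0 °C
Reagents that add atoms: hydrogen peroxide, OO
Why: Anti-Markovnikov hydroboration–oxidation; 9-BBN adds to the terminal alkene and leaves the 2,2,6,6-tetrasubstituted ketone alone, and alkaline peroxide converts C–B into C–OH.

**Step 4**
Reactants: 7 (2R)-2-(3-hydroxypropyl)-2,6,6-trimethylcyclohexan-1-one
Product: 8 3-[(1R)-1,3,3-trimethyl-2-oxocyclohexyl]propanal
Conditions: Dess–Martin periodinane, NaHCO3, CH2Cl2, 0 °C to rt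
Reagents that add atoms: none
Why: Dess–Martin oxidation of a primary alcohol to the aldehyde under buffered conditions; the hindered ring ketone is inert.

**Step 5**
Reactants: 8 3-[(1R)-1,3,3-trimethyl-2-oxocyclohexyl]propanal
Product: 9 (2R)-2-[3-hydroxy-4-(methoxymethoxy)butyl]-2,6,6-trimethylcyclohexan-1-one (both carbinol epimers)
Conditions: Bu3SnCH2OCH2OMe, n-BuLi, THF, −78 °C; then 8, −78 °C; aq NH4Cl
Reagents that add atoms: tributyl[(methoxymethoxy)methyl]stannane, CCCC[Sn](CCCC)(CCCC)COCOC
Why: Tin–lithium exchange gives the α-alkoxy organolithium, which adds to the aldehyde at low temperature and ignores the far more hindered ring ketone. This forms C6–C7 with the C6 oxygen already in place; the carbinol configuration is irrelevant because it is oxidised next.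

**Step 6**
Reactants: 9 (2R)-2-[3-hydroxy-4-(methoxymethoxy)butyl]-2,6,6-trimethylcyclohexan-1-one
Product: 10 (2R)-2-[4-(methoxymethoxy)-3-oxobutyl]-2,6,6-trimethylcyclohexan-1-one
Conditions: Dess–Martin periodinane, NaHCO3, CH2Cl2, rt
Reagents that add atoms: none
Why: Dess–Martin oxidation of the secondary alcohol to the α-alkoxy ketone; neutral conditions avoid premature aldol chemistry.

**Step 7**
Reactants: 10 (2R)-2-[4-(methoxymethoxy)-3-oxobutyl]-2,6,6-trimethylcyclohexan-1-one
Product: 12 (4aR)-1-(methoxymethoxy)-4a,8,8-trimethyl-4,4a,5,6,7,8-hexahydronaphthalen-2(3H)-one, via aldol adduct 11 (not isolated)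
Conditions: NaOMe, MeOH, 65 °C
Reagents that add atoms: none
Why: This is a base-mediated intramolecular aldol condensation, the second stage of a Robinson annulation: methoxide enolises the side-chain ketone reversibly at C6 and C8, the C6 enolate adds to the ring carbonyl C5 to give β-hydroxy ketone 11, and E1cB loss of the C5 hydroxyl through the same enolate gives the conjugated 6-alkoxy enone 12. Ring B closes in the 6-(enolendo)-exo-trig mode, since the enolate C6=C7 bond lies inside the new ring, which is a favoured closure. No stereocentre is created, because C5 and C6 end up sp2, and C10 is quaternary and cannot epimerise. Regioselectivity comes from the substrate: the C8 enolate could only close a four-membered ring, and the ring ketone has no α-hydrogen because C4 and C10 are quaternary, so it can act only as acceptor. Addition to the tetrasubstituted carbonyl is uphill, and the dehydration to the conjugated enone is what draws the equilibria forward. The MOM ether is inert to alkoxide and cannot leave from C6, so the C6 oxygen is carried through the ring closure.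

**Step 8**
Reactants: 12 (4aR)-1-(methoxymethoxy)-4a,8,8-trimethyl-4,4a,5,6,7,8-hexahydronaphthalen-2(3H)-one
Product: 14 (1S,4aR,8aS)-1-(methoxymethoxy)-4a,8,8-trimethyloctahydronaphthalen-2(1H)-one [H5α; 6β-OMOM], via lithium enolate 13 (not isolated)
Conditions: Li, NH3/THF, t-BuOH (1 equiv), −78 °C; isoprene; then solid NH4Cl, −78 °C to rt
Reagents that add atoms: none
Why: Dissolving-metal (Birch-type) reduction of the enone: protonation of the β-carbon C5 on the α face gives the trans ring fusion and leaves the C6=C7 enolate 13. After excess lithium is destroyed, kinetic protonation at C6 should come from the α face, because the β face is screened by the axial 4β and C10 methyl groups, giving the axial 6β-ether. The ether oxygen survives because it sits on an enolate carbon while metal is present.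

**Step 9**
Reactants: 14 (1S,4aR,8aS)-1-(methoxymethoxy)-4a,8,8-trimethyloctahydronaphthalen-2(1H)-one
Product: 16 (1S,3S,4aR,8aS)-1-(methoxymethoxy)-3,4a,8,8-tetramethyloctahydronaphthalen-2(1H)-one [8α-methyl], via lithium enolate 15 (not isolated)
Conditions: LiN(i-Pr)2, THF, −78 °C; MeI, −78 to −30 °C
Reagents that add atoms: iodomethane, CI
Why: Kinetic enolate alkylation: the amide base removes a C8 methylene hydrogen in preference to the hindered equatorial C6–H on the alkoxy-bearing carbon. Methyl iodide approaches C8 anti to the axial C10 methyl, so the equatorial 8α-methyl ketone is expected; this centre is removed in step 11.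

**Step 10**
Reactants: 16 (1S,3S,4aR,8aS)-1-(methoxymethoxy)-3,4a,8,8-tetramethyloctahydronaphthalen-2(1H)-one
Product: 18 trimethyl{[(1S,4aR,8aS)-1-(methoxymethoxy)-3,4a,8,8-tetramethyl-1,4,4a,5,6,7,8,8a-octahydronaphthalen-2-yl]oxy}silane, via lithium enolate 17 (not isolated)
Conditions: LiN(i-Pr)2, THF, −78 to −40 °C; Me3SiCl, Et3N, −78 °C
Reagents that add atoms: chlorotrimethylsilane, C[Si](C)(C)Cl
Why: Kinetic deprotonation is expected at C8, whose axial 8β-hydrogen is aligned with the carbonyl π system. The remaining C6 hydrogen is equatorial and sits on the alkoxy-bearing carbon beside the C4 gem-dimethyl group. O-silylation then gives the regiodefined silyl enol ether.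

**Step 11**
Reactants: 18 trimethyl{[(1S,4aR,8aS)-1-(methoxymethoxy)-3,4a,8,8-tetramethyl-1,4,4a,5,6,7,8,8a-octahydronaphthalen-2-yl]oxy}silane
Product: 19 (1S,4aR,8aS)-1-(methoxymethoxy)-3,4a,8,8-tetramethyl-4a,5,6,7,8,8a-hexahydronaphthalen-2(1H)-one [8-methyl-8-en-7-one]
Conditions: Pd(OAc)2 (1.1 equiv), MeCN, rt
Reagents that add atoms: none
Why: Saegusa–Ito oxidation: divalent palladium forms the C8 palladium enolate from 18, and β-hydride elimination of a C9 hydrogen gives the conjugated endocyclic enone.

**Step 12**
Reactants: 20 (S)-malic acid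
Product: 21 2-[(2S,4S)-2-tert-butyl-5-oxo-1,3-dioxolan-4-yl]acetic acid (cis)
Conditions: t-BuCHO, TsOH (cat.), H2SO4 (cat.), pentane, reflux, Dean–Stark; crystallisation
Reagents that add atoms: pivalaldehyde, CC(C)(C)C=O
Why: Acid-catalysed acetalisation of the α-hydroxy acid unit (first stage of self-regeneration of stereocentres). The cis-dioxolanone is the preferred diastereomer and is purified by crystallisation; the acetal carbon now stores the chirality of the carbinol carbon.

**Step 13**
Reactants: 21 2-[(2S,4S)-2-tert-butyl-5-oxo-1,3-dioxolan-4-yl]acetic acid; 22 allyl bromide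
Product: 24 2-[(2S,4S)-2-tert-butyl-5-oxo-4-(prop-2-en-1-yl)-1,3-dioxolan-4-yl]acetic acid, via dilithium enolate carboxylate 23 (not isolated)
Conditions: LiN(SiMe3)2 (2.2 equiv), THF, −78 °C; 22, −78 to −30 °C; aq HCl
Reagents that add atoms: none
Why: Two equivalents of base give the carboxylate/dioxolanone enolate 23, which is alkylated anti to the tert-butyl group, on the face the hydrogen left. Allyl therefore replaces H with retention and fixes the future C13 (allyl CH2 = C12, CH2CO2H = C14/C15, ring carbonyl = C16).

**Step 14**
Reactants: 24 2-[(2S,4S)-2-tert-butyl-5-oxo-4-(prop-2-en-1-yl)-1,3-dioxolan-4-yl]acetic acid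
Product: 25 (3S)-3-(hydroxymethyl)hex-5-ene-1,3-diol
Conditions: LiAlH4, THF, 0 °C to reflux; aq NaOH work-up
Reagents that add atoms: none
Why: Hydride reduction of the acid and of the dioxolanone carbonyl; the hemiacetal collapses and the released pivalaldehyde is reduced to volatile neopentyl alcohol. The quaternary carbinol is untouched.

**Step 15**
Reactants: 25 (3S)-3-(hydroxymethyl)hex-5-ene-1,3-diol
Product: 26 2-[(4S)-2,2-dimethyl-4-(prop-2-en-1-yl)-1,3-dioxolan-4-yl]ethan-1-ol
Conditions: Me2C(OMe)2, TsOH (cat.), acetone, rt
Reagents that add atoms: 2,2-dimethoxypropane, COC(C)(C)OC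
Why: Acetonide formation under thermodynamic control prefers the five-membered dioxolane across the 1,2-diol (O13, O16). The six-membered alternative would place a substituent of the quaternary carbon syn-axial to an acetal methyl. The C15 hydroxyl stays free.

**Step 16**
Reactants: 26 2-[(4S)-2,2-dimethyl-4-(prop-2-en-1-yl)-1,3-dioxolan-4-yl]ethan-1-ol
Product: 27 tert-butyl{2-[(4S)-2,2-dimethyl-4-(prop-2-en-1-yl)-1,3-dioxolan-4-yl]ethoxy}dimethylsilane
Conditions: t-BuMe2SiCl, imidazole, CH2Cl2, rt
Reagents that add atoms: tert-butyldimethylsilyl chloride, CC(C)(C)[Si](C)(C)Cl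
Why: Standard silylation of the only free (primary) hydroxyl; it marks C15 for later oxidation and tolerates all organometallic steps.

**Step 17**
Reactants: 27 tert-butyl{2-[(4S)-2,2-dimethyl-4-(prop-2-en-1-yl)-1,3-dioxolan-4-yl]ethoxy}dimethylsilane
Product: 29 2-[(4S)-4-(2-{[tert-butyl(dimethyl)silyl]oxy}ethyl)-2,2-dimethyl-1,3-dioxolan-4-yl]ethan-1-ol, via ozonide 28 (not isolated)
Conditions: O3, CH2Cl2, −78 °C; then NaBH4, MeOH, −78 to 0 °C
Reagents that add atoms: ozone, [O-][O+]=O
Why: Ozonolysis of the terminal alkene and hydride reduction of ozonide 28 shorten the allyl group by one carbon to the 2-hydroxyethyl arm (C12–C11).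

**Step 18**
Reactants: 29 2-[(4S)-4-(2-{[tert-butyl(dimethyl)silyl]oxy}ethyl)-2,2-dimethyl-1,3-dioxolan-4-yl]ethan-1-ol
Product: 30 tert-butyl{2-[(4R)-4-(2-bromoethyl)-2,2-dimethyl-1,3-dioxolan-4-yl]ethoxy}dimethylsilane
Conditions: CBr4, PPh3, imidazole, CH2Cl2, 0 °C
Reagents that add atoms: carbon tetrabromide, BrC(Br)(Br)Br
Why: Appel bromination under buffered conditions; acetonide and silyl ether are untouched. The descriptor changes from S to R only because bromine changes the priorities.

**Step 19**
Reactants: 19 (1S,4aR,8aS)-1-(methoxymethoxy)-3,4a,8,8-tetramethyl-4a,5,6,7,8,8a-hexahydronaphthalen-2(1H)-one; 30 tert-butyl{2-[(4R)-4-(2-bromoethyl)-2,2-dimethyl-1,3-dioxolan-4-yl]ethoxy}dimethylsilane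
Product: 32 (13S)-15-(tert-butyldimethylsilyloxy)-13,16-(isopropylidenedioxy)-6β-(methoxymethoxy)-7-(trimethylsilyloxy)-9βH-labd-7-ene [side chain 9α], via Grignard reagent 31 (not isolated)
Conditions: 30, Mg, THF, rt; then CuBr·SMe2 (15 mol %), HMPA, Me3SiCl, 19, THF, −78 to −40 °C; Et3N, cold aq NaHCO3
Reagents that add atoms: chlorotrimethylsilane, C[Si](C)(C)Cl
Why: Copper-catalysed conjugate addition of a Grignard reagent accelerated by chlorosilane. Addition at C9 should occur anti to the C10 methyl, as in 1α-alkylation of steroidal 1-en-3-ones, and the enolate is trapped regiospecifically as silyl enol ether 32. The C9 centre is erased in step 20.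

**Step 20**
Reactants: 32 (13S)-15-(tert-butyldimethylsilyloxy)-13,16-(isopropylidenedioxy)-6β-(methoxymethoxy)-7-(trimethylsilyloxy)-9βH-labd-7-ene
Product: 33 (13S)-15-(tert-butyldimethylsilyloxy)-13,16-(isopropylidenedioxy)-6β-(methoxymethoxy)labd-8-en-7-one
Conditions: Pd(OAc)2 (1.2 equiv), MeCN, rt to 40 °C
Reagents that add atoms: none
Why: Saegusa–Ito oxidation: the divalent palladium enolate from 32 loses the C9 hydrogen by β-hydride elimination to give the tetrasubstituted enone, the same addition/dehydrosilylation sequence used for 3-alkyl-2-methylcyclohexenones. Silyl ether, acetonide and MOM ether are unaffected.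

**Step 21**
Reactants: 33 (13S)-15-(tert-butyldimethylsilyloxy)-13,16-(isopropylidenedioxy)-6β-(methoxymethoxy)labd-8-en-7-one
Product: 34 (13S)-15-hydroxy-13,16-(isopropylidenedioxy)-6β-(methoxymethoxy)labd-8-en-7-one
Conditions: Bu4NF, AcOH, THF, 0 °C to rt
Reagents that add atoms: none
Why: Fluoride cleavage of the primary silyl ether; buffering with acetic acid protects the C6 centre next to the ketone from base.

**Step 22**
Reactants: 34 (13S)-15-hydroxy-13,16-(isopropylidenedioxy)-6β-(methoxymethoxy)labd-8-en-7-one
Product: 35 (13S)-13,16-(isopropylidenedioxy)-6β-(methoxymethoxy)-7-oxolabd-8-en-15-oic acid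
Conditions: TEMPO (cat.), PhI(OAc)2, MeCN/H2O (pH 7 buffer), rt
Reagents that add atoms: water, O
Why: Oxoammonium-mediated oxidation takes the only free alcohol through the aldehyde hydrate to the acid; the enone and both acetals are inert.

**Step 23**
Reactants: 35 (13S)-13,16-(isopropylidenedioxy)-6β-(methoxymethoxy)-7-oxolabd-8-en-15-oic acid
Product: 38 (5S,6S,10S,13S)-6β,13-dihydroxy-7-oxolabd-8-en-15,16-olide (target), via dihydroxy acid 36 (not isolated), via lactone MOM ether 37 (not isolated)
Conditions: 3 M aq HCl, THF, 40 °C
Reagents that add atoms: none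
Why: Acid hydrolysis removes the acetonide first (36); the primary C16 hydroxyl then lactonises onto C15 to give 37, since the tertiary hydroxyl could only form a β-lactone; hydrolysis of the MOM acetal frees the 6β-hydroxyl. Acid is used because base would epimerise C6 and dehydrate the β-hydroxy lactone.

## Compound list

1 | 2,2,6-trimethylcyclohexan-1-one (racemic) | CC1CCCC(C)(C)C1=O | starting material
2 | allyl chloroformate | C=CCOC(Cl)=O | starting material
3 | lithium 2,6,6-trimethylcyclohex-1-en-1-olate | [Li]OC1=C(C)CCCC1(C)C | intermediate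
4 | allyl 2,6,6-trimethylcyclohex-1-en-1-yl carbonate | C=CCOC(=O)OC1=C(C)CCCC1(C)C | intermediate
5 | (2R)-2-allyl-2,6,6-trimethylcyclohexan-1-one | C=CC[C@@]1(C)CCCC(C)(C)C1=O | intermediate
6 | 9-{3-[(1S)-1,3,3-trimethyl-2-oxocyclohexyl]propyl}-9-borabicyclo[3.3.1]nonane | C1CCC2CCCC1B2CCC[C@@]1(C)CCCC(C)(C)C1=O | intermediate
7 | (2R)-2-(3-hydroxypropyl)-2,6,6-trimethylcyclohexan-1-one | OCCC[C@@]1(C)CCCC(C)(C)C1=O | intermediate
8 | 3-[(1R)-1,3,3-trimethyl-2-oxocyclohexyl]propanal | O=CCC[C@@]1(C)CCCC(C)(C)C1=O | intermediate
9 | (2R)-2-[3-hydroxy-4-(methoxymethoxy)butyl]-2,6,6-trimethylcyclohexan-1-one (carbinol epimers) | COCOCC(O)CC[C@@]1(C)CCCC(C)(C)C1=O | intermediate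
10 | (2R)-2-[4-(methoxymethoxy)-3-oxobutyl]-2,6,6-trimethylcyclohexan-1-one | COCOCC(=O)CC[C@@]1(C)CCCC(C)(C)C1=O | intermediate
11 | (4aR)-8a-hydroxy-1-(methoxymethoxy)-4a,8,8-trimethyloctahydronaphthalen-2(1H)-one (C1/C8a epimers) | COCOC1C(=O)CC[C@@]2(C)CCCC(C)(C)C12O | intermediate
12 | (4aR)-1-(methoxymethoxy)-4a,8,8-trimethyl-4,4a,5,6,7,8-hexahydronaphthalen-2(3H)-one | O=C1CC[C@@]2(C)CCCC(C)(C)C2=C1OCOC | intermediate
13 | lithium (4aR,8aS)-1-(methoxymethoxy)-4a,8,8-trimethyl-3,4,4a,5,6,7,8,8a-octahydronaphthalen-2-olate | [Li]OC1=C(OCOC)[C@H]2C(C)(C)CCC[C@]2(C)CC1 | intermediate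
14 | (1S,4aR,8aS)-1-(methoxymethoxy)-4a,8,8-trimethyloctahydronaphthalen-2(1H)-one | O=C1CC[C@@]2(C)CCCC(C)(C)[C@@H]2[C@@H]1OCOC | intermediate
15 | lithium (1S,4aR,8aS)-1-(methoxymethoxy)-4a,8,8-trimethyl-1,4,4a,5,6,7,8,8a-octahydronaphthalen-2-olate | [Li]OC1=CC[C@@]2(C)CCCC(C)(C)[C@@H]2[C@@H]1OCOC | intermediate
16 | (1S,3S,4aR,8aS)-1-(methoxymethoxy)-3,4a,8,8-tetramethyloctahydronaphthalen-2(1H)-one | O=C1[C@@H](C)C[C@@]2(C)CCCC(C)(C)[C@@H]2[C@@H]1OCOC | intermediate
17 | lithium (1S,4aR,8aS)-1-(methoxymethoxy)-3,4a,8,8-tetramethyl-1,4,4a,5,6,7,8,8a-octahydronaphthalen-2-olate | [Li]OC1=C(C)C[C@@]2(C)CCCC(C)(C)[C@@H]2[C@@H]1OCOC | intermediate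
18 | trimethyl{[(1S,4aR,8aS)-1-(methoxymethoxy)-3,4a,8,8-tetramethyl-1,4,4a,5,6,7,8,8a-octahydronaphthalen-2-yl]oxy}silane | C[Si](C)(C)OC1=C(C)C[C@@]2(C)CCCC(C)(C)[C@@H]2[C@@H]1OCOC | intermediate
19 | (1S,4aR,8aS)-1-(methoxymethoxy)-3,4a,8,8-tetramethyl-4a,5,6,7,8,8a-hexahydronaphthalen-2(1H)-one | O=C1C(C)=C[C@@]2(C)CCCC(C)(C)[C@@H]2[C@@H]1OCOC | intermediate
20 | (S)-malic acid | OC(=O)C[C@H](O)C(O)=O | starting material
21 | 2-[(2S,4S)-2-tert-butyl-5-oxo-1,3-dioxolan-4-yl]acetic acid | OC(=O)C[C@@H]1O[C@H](C(C)(C)C)OC1=O | intermediate
22 | allyl bromide | C=CCBr | starting material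
23 | dilithium enolate carboxylate of 21 (acetal carbon unchanged) | [Li]OC(=O)CC1=C(O[Li])O[C@@H](C(C)(C)C)O1 | intermediate
24 | 2-[(2S,4S)-2-tert-butyl-5-oxo-4-(prop-2-en-1-yl)-1,3-dioxolan-4-yl]acetic acid | OC(=O)C[C@]1(CC=C)O[C@H](C(C)(C)C)OC1=O | intermediate
25 | (3S)-3-(hydroxymethyl)hex-5-ene-1,3-diol | OCC[C@](CC=C)(O)CO | intermediate
26 | 2-[(4S)-2,2-dimethyl-4-(prop-2-en-1-yl)-1,3-dioxolan-4-yl]ethan-1-ol | OCC[C@]1(CC=C)OC(C)(C)OC1 | intermediate
27 | tert-butyl{2-[(4S)-2,2-dimethyl-4-(prop-2-en-1-yl)-1,3-dioxolan-4-yl]ethoxy}dimethylsilane | CC(C)(C)[Si](C)(C)OCC[C@]1(CC=C)OC(C)(C)OC1 | intermediate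
28 | 3-{[(4R)-4-(2-{[tert-butyl(dimethyl)silyl]oxy}ethyl)-2,2-dimethyl-1,3-dioxolan-4-yl]methyl}-1,2,4-trioxolane | CC(C)(C)[Si](C)(C)OCC[C@]1(CC2OOCO2)OC(C)(C)OC1 | intermediate
29 | 2-[(4S)-4-(2-{[tert-butyl(dimethyl)silyl]oxy}ethyl)-2,2-dimethyl-1,3-dioxolan-4-yl]ethan-1-ol | CC(C)(C)[Si](C)(C)OCC[C@]1(CCO)OC(C)(C)OC1 | intermediate
30 | tert-butyl{2-[(4R)-4-(2-bromoethyl)-2,2-dimethyl-1,3-dioxolan-4-yl]ethoxy}dimethylsilane | CC(C)(C)[Si](C)(C)OCC[C@]1(CCBr)OC(C)(C)OC1 | intermediate
31 | (2-{(4R)-4-[2-(tert-butyldimethylsilyloxy)ethyl]-2,2-dimethyl-1,3-dioxolan-4-yl}ethyl)magnesium bromide | CC(C)(C)[Si](C)(C)OCC[C@]1(CC[Mg]Br)OC(C)(C)OC1 | intermediate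
32 | (13S)-15-(tert-butyldimethylsilyloxy)-13,16-(isopropylidenedioxy)-6β-(methoxymethoxy)-7-(trimethylsilyloxy)-9βH-labd-7-ene | C[Si](C)(C)OC1=C(C)[C@@H](CC[C@]3(CCO[Si](C)(C)C(C)(C)C)COC(C)(C)O3)[C@@]2(C)CCCC(C)(C)[C@@H]2[C@@H]1OCOC | intermediate
33 | (13S)-15-(tert-butyldimethylsilyloxy)-13,16-(isopropylidenedioxy)-6β-(methoxymethoxy)labd-8-en-7-one | CC1=C(CC[C@]3(CCO[Si](C)(C)C(C)(C)C)COC(C)(C)O3)[C@@]2(C)CCCC(C)(C)[C@@H]2[C@H](OCOC)C1=O | intermediate
34 | (13S)-15-hydroxy-13,16-(isopropylidenedioxy)-6β-(methoxymethoxy)labd-8-en-7-one | CC1=C(CC[C@]3(CCO)COC(C)(C)O3)[C@@]2(C)CCCC(C)(C)[C@@H]2[C@H](OCOC)C1=O | intermediate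
35 | (13S)-13,16-(isopropylidenedioxy)-6β-(methoxymethoxy)-7-oxolabd-8-en-15-oic acid | CC1=C(CC[C@]3(CC(O)=O)COC(C)(C)O3)[C@@]2(C)CCCC(C)(C)[C@@H]2[C@H](OCOC)C1=O | intermediate
36 | (13S)-13,16-dihydroxy-6β-(methoxymethoxy)-7-oxolabd-8-en-15-oic acid | CC1=C(CC[C@@](O)(CO)CC(O)=O)[C@@]2(C)CCCC(C)(C)[C@@H]2[C@H](OCOC)C1=O | intermediate
37 | (13S)-13-hydroxy-6β-(methoxymethoxy)-7-oxolabd-8-en-15,16-olide | CC1=C(CC[C@@]3(O)COC(=O)C3)[C@@]2(C)CCCC(C)(C)[C@@H]2[C@H](OCOC)C1=O | intermediate
38 | (5S,6S,10S,13S)-6β,13-dihydroxy-7-oxolabd-8-en-15,16-olide | CC1=C(CC[C@@]2(O)COC(=O)C2)[C@@]2(C)CCCC(C)(C)[C@@H]2[C@H](O)C1=O | target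

## Step count and risks

Total step count: 23. Longest linear sequence: 16 steps (steps 1–11 and 19–23); the side chain (steps 12–18) joins at step 19.

**Step 7 (key step).** The addition to the tetrasubstituted carbonyl is reversible and unfavourable, and under hot alkoxide the C8 enolate can fragment by retro-Michael cleavage of C9–C10 before dehydration takes place. Fallback: set out from aldehyde 8. Addition of the lithium anion of diethyl [(methoxymethoxy)methyl]phosphonate (LiN(i-Pr)2, THF, −78 °C) gives hydroxy phosphonate F1, and Dess–Martin oxidation gives keto phosphonate F2. An intramolecular Horner–Wadsworth–Emmons olefination (K2CO3, 18-crown-6, toluene, 80 °C) then closes C5=C6. It deprotonates only the doubly activated C6, is irreversible, and comes back to the route at 12.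

**Step 8.** Facial selectivity in the kinetic protonation of enolate 13 at C6 may be poor, the axial 6β-ether may equilibrate to the equatorial epimer on work-up, and the C6 oxygen may be lost reductively if lithium survives into the quench. Fallback: from 12, heterogeneous hydrogenation (H2 under pressure, Rh/Al2O3 or Pd/C, EtOAc) adds both hydrogens to the α face in one syn event without an enolate and arrives directly at 14.

**Step 10.** Deprotonation may occur at C6 instead of C8 now that both α-carbons are tertiary, which would lead back toward a C5=C6 enone on oxidation. Fallback: set out from 14 and dehydrogenate before methylating. LiN(i-Pr)2/Me3SiCl gives silyl enol ether F3 (the C8 methylene is clearly preferred), and Pd(OAc)2 gives enone F4. Iodine/pyridine gives iodo enone F5, and Stille coupling with SnMe4 (Pd(PPh3)4, CuI, NMP) returns to the route at 19.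

**Step 19.** Conjugate addition may fail (competing 1,2-addition at C7 or simple enolisation) because C9 is next to the quaternary C10 and the enone carries an α-methyl. Fallback: set out from 14 through F3 and F4 as under step 10. The α-unsubstituted enone F4 is more reactive; copper-catalysed addition of 31 with Me3SiCl gives silyl enol ether F6, and Pd(OAc)2 gives enone F7. Bromination–dehydrobromination (Br2, Et3N, CH2Cl2, 0 °C) gives bromo enone F8, and Stille methylation with SnMe4 returns to the route at 33.

**Step 20.** β-Hydride elimination may go toward the C17 methyl (exocyclic alkene), or palladation of the hindered tetrasubstituted silyl enol ether may be slow. Fallback: from 32, N-bromosuccinimide (THF, 0 °C) gives the tertiary bromo ketone F9. Dehydrobromination under equilibrating conditions (LiBr, Li2CO3, DMF, 100 °C), which favour the conjugated endocyclic alkene, returns to the route at 33.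

**Step 23.** Acid may dehydrate the β-hydroxy lactone or epimerise C6 through the enol, and hydrolysis of the hindered axial MOM ether may be incomplete. Fallback: from 35, the deprotection is staged. 80% aqueous AcOH at 40 °C removes only the acetonide and closes the lactone to give 37, now isolated. Non-hydrolytic cleavage of the MOM ether with Me2BBr (CH2Cl2, −78 °C; then aq NaHCO3) then gives 38.

## Further compounds

F1 | step 7 | diethyl {2-hydroxy-1-(methoxymethoxy)-4-[(1R)-1,3,3-trimethyl-2-oxocyclohexyl]butyl}phosphonate | CCOP(=O)(OCC)C(OCOC)C(O)CC[C@@]1(C)CCCC(C)(C)C1=O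
F2 | step 7 | diethyl {1-(methoxymethoxy)-2-oxo-4-[(1R)-1,3,3-trimethyl-2-oxocyclohexyl]butyl}phosphonate | CCOP(=O)(OCC)C(OCOC)C(=O)CC[C@@]1(C)CCCC(C)(C)C1=O
F0 | step 8 | none | none
F3 | step 10 | trimethyl{[(1S,4aR,8aS)-1-(methoxymethoxy)-4a,8,8-trimethyl-1,4,4a,5,6,7,8,8a-octahydronaphthalen-2-yl]oxy}silane | C[Si](C)(C)OC1=CC[C@@]2(C)CCCC(C)(C)[C@@H]2[C@@H]1OCOC
F4 | step 10 | (1S,4aR,8aS)-1-(methoxymethoxy)-4a,8,8-trimethyl-4a,5,6,7,8,8a-hexahydronaphthalen-2(1H)-one | O=C1C=C[C@@]2(C)CCCC(C)(C)[C@@H]2[C@@H]1OCOC
F5 | step 10 | (1S,4aS,8aS)-3-iodo-1-(methoxymethoxy)-4a,8,8-trimethyl-4a,5,6,7,8,8a-hexahydronaphthalen-2(1H)-one | O=C1C(I)=C[C@@]2(C)CCCC(C)(C)[C@@H]2[C@@H]1OCOC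
F6 | step 19 | 17-nor analogue of 32 (C8–H silyl enol ether; side chain 9α) | C[Si](C)(C)OC1=C[C@@H](CC[C@]3(CCO[Si](C)(C)C(C)(C)C)COC(C)(C)O3)[C@@]2(C)CCCC(C)(C)[C@@H]2[C@@H]1OCOC
F7 | step 19 | 17-nor analogue of 33 (C8–H enone) | O=C1C=C(CC[C@]3(CCO[Si](C)(C)C(C)(C)C)COC(C)(C)O3)[C@@]2(C)CCCC(C)(C)[C@@H]2[C@@H]1OCOC
F8 | step 19 | 8-bromo-17-nor analogue of 33 | O=C1C(Br)=C(CC[C@]3(CCO[Si](C)(C)C(C)(C)C)COC(C)(C)O3)[C@@]2(C)CCCC(C)(C)[C@@H]2[C@@H]1OCOC
F9 | step 20 | 8-bromo-8,9-dihydro derivative of 33 (side chain 9α; C8 epimers) | CC1(Br)[C@@H](CC[C@]3(CCO[Si](C)(C)C(C)(C)C)COC(C)(C)O3)[C@@]2(C)CCCC(C)(C)[C@@H]2[C@H](OCOC)C1=O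
F0 | step 23 | none | none
A1 | alternative 1 | (5E,9E)-farnesylacetone | CC(C)=CCC/C(C)=C/CC/C(C)=C/CCC(C)=O
A2 | alternative 1 | sclareol oxide (8α,13-epoxy-14,15-dinorlabd-12-ene) | CC1=CC[C@@H]2[C@@]3(C)CCCC(C)(C)[C@@H]3CC[C@@]2(C)O1
A3 | alternative 2 | 6β-(triethylsilyloxy)-9-{2-[3-(triethylsilyloxy)oxetan-3-yl]ethyl} enone (oxetane in place of the lactone) | CC1=C(CCC2(O[Si](CC)(CC)CC)COC2)[C@@]2(C)CCCC(C)(C)[C@@H]2[C@H](O[Si](CC)(CC)CC)C1=O
A4 | alternative 2 | bis(triethylsilyl) ether of the target | CC1=C(CC[C@@]2(O[Si](CC)(CC)CC)COC(=O)C2)[C@@]2(C)CCCC(C)(C)[C@@H]2[C@H](O[Si](CC)(CC)CC)C1=O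
A5 | alternative 3 | 2,6-dimethyl-1,4-benzoquinone | CC1=CC(=O)C=C(C)C1=O
A6 | alternative 3 | 4-methylpenta-1,3-diene | CC(C)=CC=C
A7 | alternative 3 | cis-fused Diels–Alder adduct (ring A 2-ene, ring B 7-ene-6,9-dione) | CC1=CC(=O)[C@@H]2C(C)(C)C=CC[C@]2(C)C1=O
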